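## Analysis of the target

Atom labels C1–C11 and ring letters are used for the same positions in every intermediate. The β face is the face of ring C that carries the C4 hydroxyl of the target; α is the opposite face.

The target 34 is a tetracycle. Ring A is a 5,6-dimethyl-2-pyranone, ring B a dihydropyran whose C1 is a hemiketal, ring C the seven-membered carbocycle C1–C2–C3–C4–C5–C9–C10, and ring D a 5,5-dimethylcyclopentenone (C4, C5=C6, C7=O, C8) fused at C4–C5; C11 links C10 to ring A. It has five stereocentres: C1–OH β (ring B oxygen α), C2–OH α, C4–OH β, C9–CH3 α and C10–C11 β. Ring B is therefore trans-fused, the C2 hydroxyl is anti to both oxygenated neighbours, and the C9 methyl is anti to the C10 arm. The hemiketal can open to a 2-hydroxy-1,3-diketone in which C2 and C10 are epimerisable. The tertiary α-ketol at C4 is prone to acyloin shift and, through C8–C7, to retro-aldol cleavage, and the pyranone lactone does not tolerate hard nucleophiles. The difficulty is the run of four oxidised carbons C1–C4 on a seven-membered ring held between two other rings, with C9 the only robust carbon stereocentre. The strategy rests on C1 and C5, which flank the four-carbon unit C1–C10–C9–C5 and can each carry one oxygen: C1 keeps it as the hemiketal, while C5 can lose it because it is β to the C7 carbonyl. A four-carbon unit oxygenated at both ends, with the methyl and the C11 arm on its inner carbons, is a 2,3,4-trisubstituted furan. The remaining ring C carbons C2–C3–C4, with the carbonyl in the middle, are an oxyallyl cation joined to the furan through C8–C7–C6.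

## Retrosynthetic reasoning

**C1–OH and C2–OH.** The two hydroxyls of 34 are removed together, back to the ring-B enol ether 31 (C1=C2 conjugated with the C3 ketone). Cutting here, and not at a free 1,3-diketone, keeps C1 masked from the moment C2 receives its oxygen, so C2 is set kinetically. Forward, an epoxidation from the α face and hydrolytic opening at C1 must give the trans-diaxial diol.

**Ring B (C1–O) and C10.** The enol ether 30 is opened at the C1–O bond to the 1,3-diketone 27 with a protected pyranone hydroxyl. The pyranone oxygen can reach only C1, so cyclodehydration is regiochemically fixed. The same acid should invert C10, which is γ to the C3 carbonyl in the enol ether.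

**C4–OH, C1 oxidation level and the C5=C6 enone.** Diketone 27 comes from diol 26 by oxidation at C1. The C4 hydroxyl of 26 is removed to an extended enolate, and the C1 oxygen is reconnected to C5, which gives the oxygen-bridged diketone 23. Forward, E1cB cleavage of C5–O leaves the oxygen on C1 and creates the enone; the enolate formed at once at C4 is oxygenated before C1 is oxidised. In this order C4–H is the only acidic site and the cis C9/C10 substituents screen one face.

**C7 and C9.** Diketone 23 goes back through alcohol 22 to silyl ether 21, and 21 to the alkene 20. The C9=C10 double bond is saturated while the bridge is in place, because the bicycle has one open face and that face gives the correct C9.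

**Rings C and D (C1–C2 and C4–C5).** Cycloadduct 20 is cut at both bonds to the oxyallyl cation 19 and so to chloromethyl ketone 18. No other disconnection forms the seven- and five-membered rings together and puts oxygen on both C1 and C5. Forward, the C7 silyloxy centre must choose the furan face.

**C2–C3.** Ketone 18 is cut between the chloromethyl carbon and the carbonyl, back to Weinreb amide 17. This makes the sensitive chloroketone in the last step before the cycloaddition.

**C11–ring A.** Amide 17 is cut at the C11–pyranone bond to aldehyde 13 and pyranone 14. Reductive alkylation gives C-alkylation only.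

**C5–C6 and C7.** Aldehyde 13 goes back through lactone 9 to bromofuran 4 and epoxide 7. The bond between the furan carbon and C6 is formed by opening the epoxide at its CH2 end, so the epoxide carbon becomes C7 without change of configuration. Bromofuran 4 comes from ester 1, whose ester group directs the bromine to the carbon beside the methyl; epoxide 7 comes from ester 5.

## Alternatives that were turned down

**Alternative 1:** two-carbon ring expansion of a diquinane. The cut is at C1–C10 and C2–C3. Forward, the silyl enol ether A1 undergoes [2+2] addition with dichloroketene A2, and desilylation with retro-aldol cleavage of the old C3–C10 bond gives the dichloro-dione A3.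
- For: C1 and C3 arrive as carbonyls, C2 is functionalised, and C4 already carries its oxygen. On these points it is stronger than the chosen route, which must oxidise C1 and C4 late.
- Against: A1 is itself an enantiopure bicycle with a quaternary carbinol and the C9 centre. A3 lacks C11 and ring A, so a C–C bond must later be made at C10, next to C9, on a 2,2-dichloro-1,3-dione that bases and nucleophiles cleave. The chlorines must be removed and C2 re-oxidised, and C10 and C2 are left without control.
- Comparison: the chosen route carries C11 and ring A from the furan stage and closes rings C and D in one step.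

**Alternative 2:** aldol closure of ring D. The cut is at C4–C8. Forward, a catalytic alkoxide base converts the isopropyl enone A4 into the tetracycle A5, with the alkene geometry and C9 equilibrating through the dienolate.
- For: the C4 carbinol and ring D form without any C–H oxidation, and C1 and C2 are fixed early as a ketal and a silyl ether. This is stronger than the late C4 oxygenation of the chosen route.
- Against: A4 already contains rings A–C with four contiguous oxygenated carbons on the seven-membered ring, so the main problem is moved, not solved. The aldol joins two fully substituted carbons and may not lie on the side of A5. Its facial outcome depends on C9, which is itself equilibrating. C3 must afterwards be oxidised beside the new tertiary alcohol.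
- Comparison: the chosen route builds the carbocyclic core early from simple pieces and needs far fewer steps to reach it.

**Alternative 3:** cyclopropanation and Cope rearrangement. The cut is at C2–C3 and C9–C10. Forward, the carbenoid from vinyldiazoacetate A6 cyclopropanates the methylidene of diene A7, and the cis-divinylcyclopropane rearranges to the cycloheptadiene A8.
- For: it is convergent, a chiral dirhodium carboxylate can control the absolute configuration, and C9 and C10 are set together through a boat transition state. On C10 and on enantiocontrol it is stronger than the chosen route, which relies on a tether stereocentre and a late epimerisation.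
- Against: A8 has an ester on C2 that must be excised and replaced by a hydroxyl, C3 is a methylene that must become the ketone, and C4=C5 must be transposed into C4–OH/C5=C6. That is three oxidation-level corrections on ring C, plus ketal removal. The carbenoid must also choose between the two alkenes of A7 and tolerate the pyranone.
- Comparison: the chosen cycloaddition delivers C3 as the ketone and oxygen on C1 and C5 at the right level, so its end game is shorter.

Key step: step 13

Assumption 1: compounds 1, 5 and 14 are taken as purchasable.
Assumption 2: in the tetracyclic enol ether the trans arrangement of the C9 methyl and the C10 arm is taken to be the more stable one, so that acid equilibration in step 19 leads to it.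

## Route

Step 1
Reactants: 1 ethyl 4-methylfuran-3-carboxylate
Product: 2 ethyl 5-bromo-4-methylfuran-3-carboxylate
Conditions: NBS, DMF, 0 °C to rt
Reagents that add atoms: N-bromosuccinimide, BrN1C(=O)CCC1=O
Why: Electrophilic aromatic bromination; the ester deactivates the α-carbon next to it and the methyl activates the other, so bromine should enter beside the methyl.

Step 2
Reactants: 2 ethyl 5-bromo-4-methylfuran-3-carboxylate
Product: 3 (5-bromo-4-methylfuran-3-yl)methanol
Conditions: i-Bu2AlH, CH2Cl2, −78 to 0 °C
Reagents that add atoms: none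
Why: Hydride reduction of the ester to the primary alcohol (future C11); the furyl bromide is inert at low temperature.

Step 3
Reactants: 3 (5-bromo-4-methylfuran-3-yl)methanol
Product: 4 [(5-bromo-4-methylfuran-3-yl)methoxy]triethylsilane
Conditions: Et3SiCl, imidazole, CH2Cl2, 0 °C
Reagents that add atoms: chlorotriethylsilane, CC[Si](Cl)(CC)CC
Why: Silylation; the primary TES ether survives the organometallic steps and can later be removed beside a hindered secondary TBS ether.

Step 4
Reactants: 5 methyl 3,3-dimethylpent-4-enoate
Product: 6 methyl 3-methyl-3-(oxiran-2-yl)butanoate (racemic)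
Conditions: mCPBA, CH2Cl2, rt
Reagents that add atoms: 3-chloroperbenzoic acid, OOC(=O)c1cccc(Cl)c1
Why: Prilezhaev epoxidation of the isolated terminal alkene; the vinyl carbons become C6 and C7, and the ester carbon is C3.

Step 5
Reactants: 6 methyl 3-methyl-3-(oxiran-2-yl)butanoate (racemic)
Product: 7 methyl 3-methyl-3-[(2R)-oxiran-2-yl]butanoate
Conditions: (R,R)-[N,N'-bis(3,5-di-tert-butylsalicylidene)-1,2-cyclohexanediaminato]Co(OAc) (cat., the enantiomer that hydrolyses the (S)-epoxide), H2O (0.55 equiv), THF, 0 °C to rt
Reagents that add atoms: none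
Why: Jacobsen hydrolytic kinetic resolution; the (S)-epoxide is hydrolysed to the diol and the (R)-epoxide is left, which fixes the future C7 centre.

Step 6
Reactants: 4 [(5-bromo-4-methylfuran-3-yl)methoxy]triethylsilane; 7 methyl 3-methyl-3-[(2R)-oxiran-2-yl]butanoate
Product: 9 (5S)-4,4-dimethyl-5-{[3-methyl-4-(triethylsilyloxymethyl)furan-2-yl]methyl}oxolan-2-one, via hydroxy ester magnesium alkoxide 8 (not isolated)
Conditions: 4, t-BuLi (2 equiv), Et2O, −78 °C; MgBr2·OEt2; then 7, CuI (10 mol %), THF, −30 °C to rt
Reagents that add atoms: none
Why: Bromine–lithium exchange, transmetalation and CuI-catalysed SN2 opening of the epoxide at its CH2 end form the bond between the furan carbon and C6 with C7 untouched. The alkoxide then closes the five-membered lactone on the methyl ester (gem-dimethyl effect), which masks C7–O and C3 together.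

Step 7
Reactants: 9 (5S)-4,4-dimethyl-5-{[3-methyl-4-(triethylsilyloxymethyl)furan-2-yl]methyl}oxolan-2-one
Product: 11 (4S)-4-[tert-butyl(dimethyl)silyl]oxy-N-methoxy-N,3,3-trimethyl-5-[3-methyl-4-(triethylsilyloxymethyl)furan-2-yl]pentanamide, via hydroxy Weinreb amide 10 (not isolated)
Conditions: MeNH(OMe)·HCl, i-PrMgCl, THF, −20 to 0 °C; crude product: TBSOTf, 2,6-lutidine, CH2Cl2, −78 to 0 °C
Reagents that add atoms: N,O-dimethylhydroxylamine hydrochloride, C[NH2+]OC.[Cl-]; tert-butyldimethylsilyl triflate, CC(C)(C)[Si](C)(C)OS(=O)(=O)C(F)(F)F
Why: Aminolysis of the lactone by the chloromagnesium amide gives the Weinreb amide; immediate silylation of the hindered C7 alcohol prevents relactonisation.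

Step 8
Reactants: 11 TBS/TES-protected Weinreb amide
Product: 12 (4S)-4-[tert-butyl(dimethyl)silyl]oxy-5-[4-(hydroxymethyl)-3-methylfuran-2-yl]-N-methoxy-N,3,3-trimethylpentanamide
Conditions: PPTS, MeOH, 0 °C
Reagents that add atoms: none
Why: Acid-catalysed methanolysis removes the primary TES ether far faster than the secondary TBS ether next to the quaternary carbon.

Step 9
Reactants: 12 furylmethanol Weinreb amide
Product: 13 (4S)-4-[tert-butyl(dimethyl)silyl]oxy-5-(4-formyl-3-methylfuran-2-yl)-N-methoxy-N,3,3-trimethylpentanamide
Conditions: MnO2, CH2Cl2, rt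
Reagents that add atoms: none
Why: MnO2 oxidation of the benzylic-type furylmethanol to the aldehyde (C11).

Step 10
Reactants: 13 furan-3-carbaldehyde Weinreb amide; 14 4-hydroxy-5,6-dimethyl-2H-pyran-2-one
Product: 16 Weinreb amide carrying the 3-(furylmethyl)-4-hydroxy-5,6-dimethylpyran-2-one arm, via Knoevenagel alkylidene 15 (not isolated)
Conditions: Hantzsch ester, L-proline (20 mol %), CH2Cl2, rt
Reagents that add atoms: none
Why: Three-component reductive alkylation: Knoevenagel condensation at the pyranone C3, then conjugate hydride transfer from the dihydropyridine to the alkylidene. This gives the C11–ring A bond by C-alkylation only, which alkyl halides do not do cleanly with 4-hydroxypyranones.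

Step 11
Reactants: 16 hydroxypyranone Weinreb amide
Product: 17 Weinreb amide carrying the 4-(methoxymethoxy)-5,6-dimethyl-2-oxopyran-3-ylmethyl arm
Conditions: MOMCl, i-Pr2NEt, CH2Cl2, 0 °C
Reagents that add atoms: chloromethyl methyl ether, COCCl
Why: O-Alkylation of the acidic enol hydroxyl; the 4-alkoxy-2-pyranone is the conjugated, more stable regioisomer, and the acetal removes the acidic proton for the steps that follow.

Step 12
Reactants: 17 MOM-protected Weinreb amide
Product: 18 (5S)-5-[tert-butyl(dimethyl)silyl]oxy-1-chloro-6-{4-[(4-(methoxymethoxy)-5,6-dimethyl-2-oxo-2H-pyran-3-yl)methyl]-3-methylfuran-2-yl}-4,4-dimethylhexan-2-one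
Conditions: ICH2Cl, MeLi·LiBr, THF, −78 °C; AcOH quench
Reagents that add atoms: chloroiodomethane, ClCI
Why: LiCH2Cl, made in the flask by iodine–lithium exchange, adds to the Weinreb amide, and the stable chelate gives the chloromethyl ketone (C2–C3 bond) only on quench. The 4-alkoxy-2-pyranone is a vinylogous carbonate and a much poorer electrophile.

Step 13
Reactants: 18 chloromethyl ketone with tethered furan
Product: 20 oxygen-bridged cycloadduct (C1–O–C5 bridge on the β face; C9=C10 alkene; C3 ketone; H4 β; C7 OTBS on the bridge side of ring D), via oxyallyl cation 19 (not isolated)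
Conditions: Et3N (3 equiv), CF3CH2OH, 0.01 M, rt
Reagents that add atoms: none
Why: Et3N enolises the ketone toward C4, and loss of chloride in the ionising, weakly nucleophilic alcohol gives the oxyallyl cation 19 (C2–C3–C4). The cation adds across the two α-carbons of the furan; this is the intramolecular form of the known (4+3) cycloaddition of α-haloketone-derived oxyallyl cations with furans under amine/fluoroalcohol conditions. Ring D closes by 5-exo attack of the furan carbon C5 on C4 through the three-atom tether, helped by the gem-dimethyl group. Ring C closes when C2 bonds to C1, as the seven-membered ring bridged by the furan oxygen. C1 and C5 are set together because both bonds form on one furan face, and C4 is tied to C5 because the short tether allows only the cis ring fusion, which puts H4 on the bridge side. The one free element is which furan face reacts, and the C7 silyloxy centre decides it: in the folded transition state the OTBS group sits beside the furan oxygen, away from the C9 methyl that projects over the other face of the forming five-membered ring. Facial selectivity is therefore the selectivity the step needs, since regiochemistry is fixed by the tether; dilution and the intramolecular trap should outrun capture of 19 by the solvent.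

Step 14
Reactants: 20 oxygen-bridged cycloadduct
Product: 21 saturated bridged ketone (H9 and H10 β; C9 methyl and C10 arm α)
Conditions: H2, [Ir(cod)(PCy3)(py)]PF6 (cat.), CH2Cl2, rt
Reagents that add atoms: none
Why: Homogeneous hydrogenation of the strained tetrasubstituted alkene; the cationic iridium binds the bridging ether oxygen and delivers hydrogen to the exo face, which is also the sterically open one. This sets C9 correctly and C10 in the epimeric sense.

Step 15
Reactants: 21 saturated bridged ketone
Product: 22 C7 alcohol of the bridged ketone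
Conditions: HF·pyridine, THF, 0 °C to rt
Reagents that add atoms: none
Why: Fluoride-driven cleavage of the Si–O bond under non-basic conditions, so the β-alkoxy ketone does not eliminate.

Step 16
Reactants: 22 C7 alcohol of the bridged ketone
Product: 23 oxygen-bridged C3,C7-diketone
Conditions: Dess–Martin periodinane, pyridine, CH2Cl2, 0 °C to rt
Reagents that add atoms: none
Why: Dess–Martin oxidation of the secondary alcohol; the C7 centre has done its work, and the new ketone puts the bridge oxygen on C5 in a β-alkoxy ketone relationship.

Step 17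
Reactants: 23 oxygen-bridged C3,C7-diketone
Product: 26 C1,C4-diol (C1–OH β; C4–OH β; C5=C6–C7=O enone; C3 ketone), via enone alcohol 24 (not isolated), via C4 hydroperoxide 25 (not isolated)
Conditions: DBU, THF, 0 °C to rt; then O2 (1 atm), P(OEt)3, 0 °C
Reagents that add atoms: dioxygen, O=O
Why: E1cB: the C6 enolate expels the well-aligned C5–O bond, the oxygen stays on C1, and the C4–H (α to C3=O and γ to the enone) is deprotonated at once, so the opened ring is held as its extended enolate. Autoxidation of this enolate should place oxygen on the tertiary, doubly stabilised C4, keeping the cyclopentenone, from the β face opposite the cis C9 methyl and C10 arm. The phosphite reduces the hydroperoxide as it forms.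

Step 18
Reactants: 26 C1,C4-diol
Product: 27 C1,C3-diketone with C4 tertiary alcohol (drawn as the diketo tautomer)
Conditions: Dess–Martin periodinane, pyridine, CH2Cl2, 0 °C
Reagents that add atoms: none
Why: Dess–Martin oxidation of the only secondary alcohol; the tertiary C4 hydroxyl cannot be oxidised, and once C1 is a carbonyl the bridge cannot re-form.

Step 19
Reactants: 27 C1,C3-diketone
Product: 30 tetracyclic enol ether (ring B closed; C1=C2 conjugated with C3=O; C10–C11 β and trans to the C9 methyl), via free hydroxypyranone triketone 28 (not isolated), via C10-epimeric enol ether 29 (not isolated)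
Conditions: TFA, CH2Cl2, 0 °C to rt; then CSA, PhMe, 60 °C
Reagents that add atoms: none
Why: Acid removes the MOM acetal, and the freed pyranone hydroxyl, which can reach only C1, closes ring B by addition to the C1 carbonyl and loss of water (cyclodehydration of a 2-(hydroxyaryl-methyl)-1,3-dione to the vinylogous ester). C10–H is γ to the C3 carbonyl and exchanges under acid through the 4H-pyran-type dienol, so C10 should settle trans to the C9 methyl; the mild acid should leave C9, γ to the less basic enone, untouched.

Step 20
Reactants: 30 tetracyclic enol ether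
Product: 31 C4 trimethylsilyl ether of the enol ether
Conditions: Me3SiOTf, 2,6-lutidine, CH2Cl2, −78 °C
Reagents that add atoms: trimethylsilyl triflate, C[Si](C)(C)OS(=O)(=O)C(F)(F)F
Why: Silylation of the only hydroxyl; the pseudo-axial silyloxy group screens the β face of C1=C2 and removes any hydroxyl-directed delivery of the oxidant.

Step 21
Reactants: 31 C4 trimethylsilyl ether of the enol ether
Product: 34 target CNP0525404.1, via C1–C2 epoxide 32 (not isolated), via C4 silyl ether of the target 33 (not isolated)
Conditions: DMDO, acetone, −20 to 0 °C; then AcOH–THF–H2O, rt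
Reagents that add atoms: dimethyldioxirane, CC1(C)OO1; water, O
Why: Electrophilic epoxidation of the β-alkoxy enone double bond (as with chromones) from the α face, anti to the C4 silyloxy group that lies 1,3 to C2 across the C3 carbonyl. Hydrolytic opening at the ketal carbon C1 with inversion gives C1–OH β and C2–OH α with ring B trans-fused, and the same medium hydrolyses the tertiary silyl ether.

## Compound list

1 | ethyl 4-methylfuran-3-carboxylate | CCOC(=O)c1cocc1C | starting material
2 | ethyl 5-bromo-4-methylfuran-3-carboxylate | CCOC(=O)c1coc(Br)c1C | intermediate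
3 | (5-bromo-4-methylfuran-3-yl)methanol | OCc1coc(Br)c1C | intermediate
4 | [(5-bromo-4-methylfuran-3-yl)methoxy]triethylsilane | CC[Si](CC)(CC)OCc1coc(Br)c1C | intermediate
5 | methyl 3,3-dimethylpent-4-enoate | COC(=O)CC(C)(C)C=C | starting material
6 | methyl 3-methyl-3-(oxiran-2-yl)butanoate, racemic | COC(=O)CC(C)(C)C1CO1 | intermediate
7 | methyl 3-methyl-3-[(2R)-oxiran-2-yl]butanoate | COC(=O)CC(C)(C)[C@@H]1CO1 | intermediate
8 | methyl (4S)-4-hydroxy-3,3-dimethyl-5-[3-methyl-4-(triethylsilyloxymethyl)furan-2-yl]pentanoate, present as its magnesium alkoxide, not isolated | COC(=O)CC(C)(C)[C@@H](O)Cc1occ(CO[Si](CC)(CC)CC)c1C | intermediate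
9 | (5S)-4,4-dimethyl-5-{[3-methyl-4-(triethylsilyloxymethyl)furan-2-yl]methyl}oxolan-2-one | O=C1CC(C)(C)[C@H](Cc2occ(CO[Si](CC)(CC)CC)c2C)O1 | intermediate
10 | (4S)-4-hydroxy-N-methoxy-N,3,3-trimethyl-5-[3-methyl-4-(triethylsilyloxymethyl)furan-2-yl]pentanamide, not isolated | CON(C)C(=O)CC(C)(C)[C@@H](O)Cc1occ(CO[Si](CC)(CC)CC)c1C | intermediate
11 | (4S)-4-[tert-butyl(dimethyl)silyl]oxy-N-methoxy-N,3,3-trimethyl-5-[3-methyl-4-(triethylsilyloxymethyl)furan-2-yl]pentanamide | CON(C)C(=O)CC(C)(C)[C@@H](O[Si](C)(C)C(C)(C)C)Cc1occ(CO[Si](CC)(CC)CC)c1C | intermediate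
12 | (4S)-4-[tert-butyl(dimethyl)silyl]oxy-5-[4-(hydroxymethyl)-3-methylfuran-2-yl]-N-methoxy-N,3,3-trimethylpentanamide | CON(C)C(=O)CC(C)(C)[C@@H](O[Si](C)(C)C(C)(C)C)Cc1occ(CO)c1C | intermediate
13 | (4S)-4-[tert-butyl(dimethyl)silyl]oxy-5-(4-formyl-3-methylfuran-2-yl)-N-methoxy-N,3,3-trimethylpentanamide | CON(C)C(=O)CC(C)(C)[C@@H](O[Si](C)(C)C(C)(C)C)Cc1occ(C=O)c1C | intermediate
14 | 4-hydroxy-5,6-dimethyl-2H-pyran-2-one | Cc1oc(=O)cc(O)c1C | starting material
15 | Knoevenagel adduct, 3-(furylmethylidene)-5,6-dimethylpyran-2,4-dione of 13, not isolated | CON(C)C(=O)CC(C)(C)[C@@H](O[Si](C)(C)C(C)(C)C)Cc1occ(C=C2C(=O)OC(C)=C(C)C2=O)c1C | intermediate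
16 | Weinreb amide with the 3-(furylmethyl)-4-hydroxy-5,6-dimethylpyran-2-one arm | CON(C)C(=O)CC(C)(C)[C@@H](O[Si](C)(C)C(C)(C)C)Cc1occ(Cc2c(O)c(C)c(C)oc2=O)c1C | intermediate
17 | Weinreb amide with the 4-(methoxymethoxy)pyranone arm | CON(C)C(=O)CC(C)(C)[C@@H](O[Si](C)(C)C(C)(C)C)Cc1occ(Cc2c(OCOC)c(C)c(C)oc2=O)c1C | intermediate
18 | (5S)-5-[tert-butyl(dimethyl)silyl]oxy-1-chloro-6-{4-[(4-(methoxymethoxy)-5,6-dimethyl-2-oxo-2H-pyran-3-yl)methyl]-3-methylfuran-2-yl}-4,4-dimethylhexan-2-one | ClCC(=O)CC(C)(C)[C@@H](O[Si](C)(C)C(C)(C)C)Cc1occ(Cc2c(OCOC)c(C)c(C)oc2=O)c1C | intermediate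
19 | oxyallyl cation (C2–C3–C4) of 18, drawn as the zwitterion, not isolated | [CH2+]C([O-])=CC(C)(C)[C@@H](O[Si](C)(C)C(C)(C)C)Cc1occ(Cc2c(OCOC)c(C)c(C)oc2=O)c1C | intermediate
20 | oxygen-bridged cycloadduct: C1–O–C5 bridge β, C9=C10 alkene, C3 ketone, H4 β, C7 OTBS on the bridge side of ring D | O=C1C[C@@H]2O[C@@]3(C[C@H](O[Si](C)(C)C(C)(C)C)C(C)(C)[C@@H]13)C(C)=C2Cc2c(OCOC)c(C)c(C)oc2=O | intermediate
21 | saturated bridged ketone: H9 and H10 β, C9 methyl and C10 arm α | O=C1C[C@@H]2O[C@@]3(C[C@H](O[Si](C)(C)C(C)(C)C)C(C)(C)[C@@H]13)[C@H](C)[C@@H]2Cc2c(OCOC)c(C)c(C)oc2=O | intermediate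
22 | C7 alcohol of 21 | O=C1C[C@@H]2O[C@@]3(C[C@H](O)C(C)(C)[C@@H]13)[C@H](C)[C@@H]2Cc2c(OCOC)c(C)c(C)oc2=O | intermediate
23 | oxygen-bridged C3,C7-diketone | O=C1C[C@@H]2O[C@@]3(CC(=O)C(C)(C)[C@@H]13)[C@H](C)[C@@H]2Cc2c(OCOC)c(C)c(C)oc2=O | intermediate
24 | enone alcohol: C1–OH β, C5=C6–C7=O, C3 ketone, C4–H of undefined configuration; present as its C4 enolate, not isolated | O[C@H]1CC(=O)C2C(=CC(=O)C2(C)C)[C@H](C)[C@@H]1Cc1c(OCOC)c(C)c(C)oc1=O | intermediate
25 | C4 β-hydroperoxide of 24, not isolated | O[C@H]1CC(=O)[C@@]2(OO)C(=CC(=O)C2(C)C)[C@H](C)[C@@H]1Cc1c(OCOC)c(C)c(C)oc1=O | intermediate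
26 | C1,C4-diol: C1–OH β, C4–OH β, enone, C3 ketone | O[C@H]1CC(=O)[C@@]2(O)C(=CC(=O)C2(C)C)[C@H](C)[C@@H]1Cc1c(OCOC)c(C)c(C)oc1=O | intermediate
27 | C1,C3-diketone with C4–OH β, C10 arm α | O=C1CC(=O)[C@@]2(O)C(=CC(=O)C2(C)C)[C@H](C)[C@@H]1Cc1c(OCOC)c(C)c(C)oc1=O | intermediate
28 | 27 with free pyranone hydroxyl, not isolated | O=C1CC(=O)[C@@]2(O)C(=CC(=O)C2(C)C)[C@H](C)[C@@H]1Cc1c(O)c(C)c(C)oc1=O | intermediate
29 | tetracyclic enol ether, C10-epimer (C10–C11 α, cis to the C9 methyl), not isolated | Cc1oc(=O)c2c(c1C)OC1=CC(=O)[C@@]3(O)C(=CC(=O)C3(C)C)[C@H](C)[C@@H]1C2 | intermediate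
30 | tetracyclic enol ether: C1=C2, C3 ketone, C4–OH β, C9 methyl α, C10–C11 β | Cc1oc(=O)c2c(c1C)OC1=CC(=O)[C@@]3(O)C(=CC(=O)C3(C)C)[C@H](C)[C@H]1C2 | intermediate
31 | C4 trimethylsilyl ether of 30 | Cc1oc(=O)c2c(c1C)OC1=CC(=O)[C@@]3(O[Si](C)(C)C)C(=CC(=O)C3(C)C)[C@H](C)[C@H]1C2 | intermediate
32 | C1–C2 α-epoxide of 31, not isolated | Cc1oc(=O)c2c(c1C)O[C@]13O[C@@H]3C(=O)[C@@]4(O[Si](C)(C)C)C(=CC(=O)C4(C)C)[C@H](C)[C@H]1C2 | intermediate
33 | C4 trimethylsilyl ether of the target, not isolated | Cc1oc(=O)c2c(c1C)O[C@]1(O)[C@H](O)C(=O)[C@@]3(O[Si](C)(C)C)C(=CC(=O)C3(C)C)[C@H](C)[C@H]1C2 | intermediate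
34 | CNP0525404.1: C1–OH β, C2–OH α, C4–OH β, C9 methyl α, C10–C11 β | Cc1oc(=O)c2c(c1C)O[C@]1(O)[C@H](O)C(=O)[C@@]3(O)C(=CC(=O)C3(C)C)[C@H](C)[C@H]1C2 | target

## Step count and least certain steps

Total: 21 steps. Longest linear sequence: 19 steps (steps 1–3 and 6–21); the epoxide branch (steps 4 and 5) joins at step 6.

**Step 13 (key step).** Facial control may leak, because the C7 silyloxy group only biases a flexible three-atom tether. The unsubstituted cation 19 is also short-lived and may be captured by the solvent or collapse along the Favorskii path before it reaches the furan. Fallback: set out from Weinreb amide 17 and add dichloromethyllithium (from CH2Cl2 and n-BuLi, THF, −100 °C) to give the dichloromethyl ketone F1. Et3N in CF3CH2OH then forms a chlorine-stabilised, longer-lived oxyallyl cation, which should give the 2-chloro cycloadduct F2 through a later and more ordered transition state. Zn–Cu couple in MeOH/NH4Cl removes the chlorine and returns the route to 20.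

**Step 17.** The extended enolate is ambident, so oxygen may be taken up at C6 as well as at C4. The α-hydroperoxy ketone 25 may fragment before it is reduced, and the C1 hydroxyl may add back to C5 once the enolate is consumed. Fallback: set out from 23 and open the bridge with Et3SiOTf/Et3N (CH2Cl2, 0 °C), which should give the C1 silyl ether with ring D as a 2-silyloxycyclopentadiene, the bis-silyl compound F3. Singlet oxygen (O2, hν, tetraphenylporphyrin, −78 °C) adds across C4 and C7 of this locked s-cis diene, so oxygen can arrive only at C4; reduction with PPh3 and collapse of the endoperoxide give the C1-silylated C4 alcohol F4. HF·pyridine frees the C1 hydroxyl and the route is rejoined at 26.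

**Step 21.** The C1=C2 bond is a deactivated enol ether, so epoxidation may be slow and allow oxidation elsewhere, and attack on the β face would give the C2 epimer. Fallback: set out from diketone 27 and hydroxylate its enol at C2 with one equivalent of DMDO (acetone, −40 °C) to the 2-hydroxy-1,3-diketone F5. TFA in wet CH2Cl2 then removes the MOM group, the pyranone hydroxyl closes on C1, and C1, C2 and C10 settle under thermodynamic control to 34. This fallback relies on the natural arrangement being the stable one.

**Step 19.** Epimerisation at C10 may stop short of completion, and stronger acid risks an acyloin shift at C4 or exchange at C9. Fallback: set out from the C10-epimeric enol ether 29, isolated after the TFA stage. Silylate it to the epimeric silyl ether F6 and carry out the epoxidation and hydrolysis of step 21 to the 10-epi hemiketal F7. Then equilibrate C10 (and C1) with catalytic DBU in THF through the ring-opened C1 ketone, in which C10 is α to a free carbonyl, to reach 34; C2 is exposed to the same equilibrium.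

**Step 14.** The tetrasubstituted alkene beside the quaternary bridgehead may not reach the catalyst, or the Lewis-basic groups may bind the iridium unproductively. Fallback: set out from 20 and remove the silyl group with HF·pyridine to the alkene alcohol F8. Oxidise with Dess–Martin periodinane and treat with DBU to open the bridge to the dienone alcohol F9 (C9=C10 and C5=C6 both present, C1–OH β). Hydrogenate with the same iridium catalyst, now directed by the allylic C1 hydroxyl to the β face of C9=C10; this returns the route at 24, which is taken into the oxygenation of step 17.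

## Further compounds

F1 | step 13 | (5S)-5-[tert-butyl(dimethyl)silyl]oxy-1,1-dichloro analogue of 18 | ClC(Cl)C(=O)CC(C)(C)[C@@H](O[Si](C)(C)C(C)(C)C)Cc1occ(Cc2c(OCOC)c(C)c(C)oc2=O)c1C
F2 | step 13 | 2-chloro derivative of cycloadduct 20, C2 configuration open | O=C1C(Cl)[C@@H]2O[C@@]3(C[C@H](O[Si](C)(C)C(C)(C)C)C(C)(C)[C@@H]13)C(C)=C2Cc2c(OCOC)c(C)c(C)oc2=O
F3 | step 17 | ring-opened bis(triethylsilyl) compound: C1–OSiEt3 β, ring D as 2-(triethylsilyloxy)cyclopenta-1,3-diene | CC[Si](CC)(CC)O[C@H]1CC(=O)C2=C(C=C(O[Si](CC)(CC)CC)C2(C)C)[C@H](C)[C@@H]1Cc1c(OCOC)c(C)c(C)oc1=O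
F4 | step 17 | C1 triethylsilyl ether of diol 26 | CC[Si](CC)(CC)O[C@H]1CC(=O)[C@@]2(O)C(=CC(=O)C2(C)C)[C@H](C)[C@@H]1Cc1c(OCOC)c(C)c(C)oc1=O
F5 | step 21 | 2-hydroxy derivative of diketone 27, C2 configuration open | O=C1C(O)C(=O)[C@@]2(O)C(=CC(=O)C2(C)C)[C@H](C)[C@@H]1Cc1c(OCOC)c(C)c(C)oc1=O
F6 | step 19 | C4 trimethylsilyl ether of the C10-epimeric enol ether 29 | Cc1oc(=O)c2c(c1C)OC1=CC(=O)[C@@]3(O[Si](C)(C)C)C(=CC(=O)C3(C)C)[C@H](C)[C@@H]1C2
F7 | step 19 | 10-epi-34, C1 configuration open | Cc1oc(=O)c2c(c1C)OC1(O)[C@H](O)C(=O)[C@@]3(O)C(=CC(=O)C3(C)C)[C@H](C)[C@@H]1C2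
F8 | step 14 | C7 alcohol of cycloadduct 20 | O=C1C[C@@H]2O[C@@]3(C[C@H](O)C(C)(C)[C@@H]13)C(C)=C2Cc2c(OCOC)c(C)c(C)oc2=O
F9 | step 14 | dienone alcohol: C1–OH β, C9=C10, C5=C6–C7=O, C3 ketone | O[C@H]1CC(=O)C2C(=CC(=O)C2(C)C)C(C)=C1Cc1c(OCOC)c(C)c(C)oc1=O
A1 | alternative 1 | diquinane silyl enol ether (C3=C10) with C4 OTBS | C[C@@H]1C=C(O[Si](C)(C)C)[C@@]2(O[Si](C)(C)C(C)(C)C)C1=CC(=O)C2(C)C
A2 | alternative 1 | dichloroketene | ClC(Cl)=C=O
A3 | alternative 1 | 2,2-dichloro ring C 1,3-dione fused to ring D | O=C1C[C@@H](C)C2=CC(=O)C(C)(C)[C@@]2(O[Si](C)(C)C(C)(C)C)C(=O)C1(Cl)Cl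
A4 | alternative 2 | ring A/B/C tricycle with C4 ketone and isopropyl enone side chain | Cc1oc(=O)c2c(c1C)O[C@]1(OC)[C@H](O[Si](C)(C)C(C)(C)C)[C@@H](O[Si](CC)(CC)CC)C(=O)C(=CC(=O)C(C)C)[C@H](C)[C@H]1C2
A5 | alternative 2 | tetracycle with ring D closed, C1 methyl ketal, C2 OTBS, C3 OTES | Cc1oc(=O)c2c(c1C)O[C@]1(OC)[C@H](O[Si](C)(C)C(C)(C)C)[C@@H](O[Si](CC)(CC)CC)[C@@]3(O)C(=CC(=O)C3(C)C)[C@H](C)[C@H]1C2
A6 | alternative 3 | siloxyvinyl diazoacetate carrying the C11–pyranone arm | COC(=O)C(=[N+]=[N-])C(O[Si](C)(C)C(C)(C)C)=CCc1c(OCOC)c(C)c(C)oc1=O
A7 | alternative 3 | ring D diene: methylidene at C4, ethylidene at C5, C7 dioxolane | C=C1C(=CC)CC2(OCCO2)C1(C)C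
A8 | alternative 3 | ring C/D cyclohepta-1,4-diene with C1 silyl enol ether and C2 ester | COC(=O)C1=C(O[Si](C)(C)C(C)(C)C)[C@H](Cc2c(OCOC)c(C)c(C)oc2=O)[C@@H](C)C2=C(C1)C(C)(C)C3(OCCO3)C2
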